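**Strategy.** The target is disconnected at the cyclobutane C4–C5–C11–C10, whose 1,3-related carbons C4 and C11 are also joined by C1–C2=C3. This bicyclo[3.1.1]heptane is the signature of a ketene (C5=C4) adding across an alkene (C11=C10) held three atoms away. One thermal intramolecular [2+2] of a vinylketene, made from an acyclic geranate-derived dienoyl chloride carrying a C9 silyloxy(ethynyl) stereocentre, builds that four-membered ring, the six-membered ring, quaternary C10 and both bridgeheads, and leaves C5 as a ketone. From it C6 is grown and the second bridge (C6–C9) is closed by an intramolecular Horner–Wadsworth–Emmons reaction.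

Key step: step 6

Atom labels used throughout: the enone is C1(=O)–C2=C3(CH3). C3 is bonded to cyclobutane carbon C4 and C1 to cyclobutane carbon C11. The other two ring carbons are C5 (H, bonded to C6) and C10 (CH3, bonded to C9). C6 is C(CH3)2, C7 the carbinol carbon, C8 the angelate carbon and C9 the 2-methylbutanoate carbon. The bridge C6–C9 has a "C4 face" and a "C11 face"; in the target the C7 oxygen is on the C4 face and the C8 and C9 oxygens are on the C11 face.

Remark 1 (chemistry): a (2E)-3-methyl-2-enoyl chloride is expected to lose the proton of the C3 methyl group (syn to the acyl group), so the cycloadduct is formulated with an exocyclic C3=CH2. Step 7 moves this alkene into the ring (C2=C3); any C2=C3 isomer formed directly in step 6 converges there.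

Remark 2 (chemistry): the ethynyl group is carried as C–H (its silyl group falls off in the ester hydrolysis). The C9 silyl ether is assumed to steer the ketene to the alkene face anti to it, which gives the ring configuration of the target with C9 kept unchanged to the end.

Remark 3: (1-methoxyethyl)triphenylphosphonium chloride (from PPh3 and 1-chloroethyl methyl ether) is treated as a reagent.

**Step 1**
Reactants: 1 methyl (2E)-3,7-dimethylocta-2,6-dienoate (methyl geranate)
Product: 3 methyl (2E,6E)-3,7-dimethyl-8-oxoocta-2,6-dienoate, via allylic alcohol 2 (not isolated)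
Conditions: SeO2 (1.3 equiv), 1,4-dioxane/H2O (30:1), 80 °C
Reagents that add atoms: selenium dioxide, O=[Se]=O
Why: Allylic oxidation by SeO2 (ene reaction, then 2,3-shift) attacks the electron-rich terminal alkene and not the enoate, functionalises the (E)-methyl group, and takes the allylic alcohol on to the enal.

**Step 2**
Reactants: 3 methyl (2E,6E)-3,7-dimethyl-8-oxoocta-2,6-dienoate; 4 ethynyltrimethylsilane
Product: 5 methyl (2E,6E,8S)-8-hydroxy-3,7-dimethyl-10-(trimethylsilyl)deca-2,6-dien-9-ynoate
Conditions: (R,R)-ProPhenol (10 mol %), Ph3P=O (20 mol %), Me2Zn (3 equiv), 4 (3 equiv), toluene, 4 °C; then aq. NH4Cl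
Reagents that add atoms: none
Why: Catalytic asymmetric alkynylation in which the dinuclear zinc–ProPhenol complex adds the zinc alkynylide 1,2 to the enal (the ester is inert to Me2Zn); attack on the Re face of the formyl group gives the (8S) alcohol, the future C9, and the (S,S) ligand is taken should the sense with this α-branched enal run the other way.

**Step 3**
Reactants: 5 methyl (2E,6E,8S)-8-hydroxy-3,7-dimethyl-10-(trimethylsilyl)deca-2,6-dien-9-ynoate
Product: 6 methyl (2E,6E,8S)-8-(tert-butyldimethylsilyloxy)-3,7-dimethyl-10-(trimethylsilyl)deca-2,6-dien-9-ynoate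
Conditions: TBSCl, imidazole, DMF, 20 °C
Reagents that add atoms: tert-butyldimethylsilyl chloride, CC(C)(C)[Si](C)(C)Cl
Why: Imidazole-mediated silylation of the secondary alcohol installs the bulky group that later controls the alkene face; no stereocentre is touched.

**Step 4**
Reactants: 6 methyl (2E,6E,8S)-8-(tert-butyldimethylsilyloxy)-3,7-dimethyl-10-(trimethylsilyl)deca-2,6-dien-9-ynoate
Product: 7 (2E,6E,8R)-8-(tert-butyldimethylsilyloxy)-3,7-dimethyldeca-2,6-dien-9-ynoic acid (same spatial arrangement at the carbinol carbon; the descriptor changes because ethynyl now ranks below alkenyl)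
Conditions: LiOH·H2O (4 equiv), THF/MeOH/H2O, 40 °C; then 1 M HCl to pH 4, 0 °C
Reagents that add atoms: lithium hydroxide, [Li+].[OH-]
Why: Saponification of the conjugated methyl ester, in a medium that also cleaves the C(sp)–SiMe3 bond while the secondary silyl ether and both (E)-alkenes survive.

**Step 5**
Reactants: 7 (2E,6E,8R)-8-(tert-butyldimethylsilyloxy)-3,7-dimethyldeca-2,6-dien-9-ynoic acid
Product: 8 (2E,6E,8R)-8-(tert-butyldimethylsilyloxy)-3,7-dimethyldeca-2,6-dien-9-ynoyl chloride
Conditions: 1-chloro-N,N,2-trimethylprop-1-en-1-amine (1.2 equiv), CH2Cl2, 0 → 20 °C; concentrated and used crude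
Reagents that add atoms: 1-chloro-N,N,2-trimethylprop-1-en-1-amine, CC(C)=C(Cl)N(C)C
Why: The α-chloroenamine makes the acid chloride under neutral conditions without free HCl, which spares the allylic, propargylic silyl ether.

**Step 6**
Reactants: 8 (2E,6E,8R)-8-(tert-butyldimethylsilyloxy)-3,7-dimethyldeca-2,6-dien-9-ynoyl chloride
Product: 10 7-methyl-2-methylidene-7-[(1R)-1-(tert-butyldimethylsilyloxy)prop-2-yn-1-yl]bicyclo[3.1.1]heptan-6-one (C5 ketone, C3=CH2, C10 methyl syn to the C1–C3 bridge), via vinylketene 9 (not isolated)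
Conditions: Et3N (5 equiv), toluene, reflux; 8 added over 6 h to a final 0.005 M
Reagents that add atoms: none
Why: Et3N removes HCl in a 1,4-sense, taking a proton from the C3 methyl group that lies syn to the acyl chloride, and the cross-conjugated vinylketene 9 adds through its C5=C4 bond to the C11=C10 alkene in a thermal, asynchronous [2+2] that is suprafacial on the alkene: electrophilic C5 engages C11 first and the positive charge growing on tertiary C10 is quenched by C4. The closest known reaction is the intramolecular cycloaddition of vinylketenes from 3-methyl-2-enoyl chlorides to trisubstituted alkenes, which gives 2-methylenebicyclo[3.1.1]heptan-6-ones. The six-membered ring (C5, C4, C3, C2, C1, C11) closes by bonding of C5 to the tether-bearing alkene carbon C11 (exo with respect to C11=C10) and the cyclobutanone by collapse of C10 onto C4, the crossed mode that the three-atom tether C3–C2–C1 enforces. At C10 the methyl group ends syn to the C1–C3 bridge and the C9 chain anti because the (E)-alkene geometry is retained, C4 and C11 are bridgeheads whose relative configuration the bicycle dictates, and the absolute sense comes from C9: the ketene approaches the alkene face opposite the bulky silyloxy group in the rotamer that keeps the C9 hydrogen next to the C10 methyl and the slim ethynyl group over the alkene. The step needs regioselective proton loss (methyl, not C2), C5-to-C11 regiochemistry, reaction at the alkene and not the alkyne, and facial selectivity; these rest on the syn methyl of the (2E) chloride, cation stabilisation at C10, the short tether to the more nucleophilic alkene and the C9 silyl ether, with high dilution holding back ketene dimerisation.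

**Step 7**
Reactants: 10 7-methyl-2-methylidene-7-[(1R)-1-(tert-butyldimethylsilyloxy)prop-2-yn-1-yl]bicyclo[3.1.1]heptan-6-one
Product: 13 2,7-dimethyl-7-[(1R)-1-(tert-butyldimethylsilyloxy)prop-2-yn-1-yl]bicyclo[3.1.1]hept-2-en-6-one (C2=C3 isomer), via allylic sulfinic acid 11 (not isolated), via rearranged sulfinic acid 12 (not isolated)
Conditions: liquid SO2/CH2Cl2 (1:1), sealed tube, 20 °C
Reagents that add atoms: none
Why: SO2-mediated olefin isomerisation (ene reaction at the =CH2 carbon, 1,3-shift of the sulfinic acid, retro-ene loss of SO2) moves the alkene to the more stable trisubstituted ring position without carbocations, as known for β-pinene to α-pinene; no stereocentre is touched.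

**Step 8**
Reactants: 13 2,7-dimethyl-7-[(1R)-1-(tert-butyldimethylsilyloxy)prop-2-yn-1-yl]bicyclo[3.1.1]hept-2-en-6-one
Product: 14 6-(1-methoxyethylidene)-2,7-dimethyl-7-[(1R)-1-(tert-butyldimethylsilyloxy)prop-2-yn-1-yl]bicyclo[3.1.1]hept-2-ene (enol ether C5=C6(OCH3)CH3, E/Z mixture)
Conditions: (1-methoxyethyl)triphenylphosphonium chloride (1.5 equiv), KN(SiMe3)2 (1.4 equiv), THF, 0 °C; then 13, 0 → 50 °C
Reagents that add atoms: (1-methoxyethyl)triphenylphosphonium chloride, COC(C)[P+](c1ccccc1)(c1ccccc1)c1ccccc1.[Cl-]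
Why: Wittig olefination of the strained, non-enolisable cyclobutanone with an α-methoxyalkylidene ylide (a masked acetyl group) attaches C6; both enol ether isomers give the same ketone later and the ylide is too weak a base to deprotonate the alkyne.

**Step 9**
Reactants: 14 enol ether C5=C6(OCH3)CH3 with terminal alkyne
Product: 16 diethyl alkynylphosphonate of 14 (C8≡C7–P(O)(OEt)2), via lithium acetylide 15 (not isolated)
Conditions: n-BuLi (1.05 equiv), THF, −78 °C; then ClP(O)(OEt)2, −78 → 0 °C
Reagents that add atoms: diethyl chlorophosphate, CCOP(=O)(Cl)OCC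
Why: Deprotonation of the only acidic site and phosphorylation of the acetylide give the 1-alkynylphosphonate that marks C7 as the future nucleophile.

**Step 10**
Reactants: 16 diethyl alkynylphosphonate of 14
Product: 17 diethyl {2-oxo-3-(tert-butyldimethylsilyloxy)-3-[6-acetyl-2,7-dimethylbicyclo[3.1.1]hept-2-en-7-yl]propyl}phosphonate (C5 acetyl on the face of the C9 chain, C8 ketone, C7 CH2P(O)(OEt)2)
Conditions: (Ph3P)AuCl (5 mol %), AgOTf (5 mol %), PPTS (10 mol %), 1,4-dioxane/H2O (10:1), 50 °C
Reagents that add atoms: water, O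
Why: Gold-catalysed hydration of a 1-alkynylphosphonate places oxygen on C8 (β to phosphorus), and the same mildly acidic medium hydrolyses the enol ether by protonating C5 from the open face syn to the C1–C3 bridge, which leaves the acetyl group on the face of the C9 chain.

**Step 11**
Reactants: 17 acetyl β-ketophosphonate
Product: 18 tricyclic dienone C6(CH3)=C7H–C8(=O) with C9–OTBS on the C11 face (bridge C6–C9 closed; tricyclo[5.4.0.0(2,8)]undecane skeleton)
Conditions: K2CO3 (3 equiv), 18-crown-6 (1 equiv), toluene, 0.01 M, 70 °C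
Reagents that add atoms: none
Why: Intramolecular Horner–Wadsworth–Emmons olefination of the C7 phosphonate anion with the C6 methyl ketone forms C6=C7 and the bridging ring (seven-membered through C4 or C11) between the two cis-1,3 arms of the cyclobutane; only the C5 epimer drawn can close and base equilibrates the other into it.

**Step 12**
Reactants: 18 tricyclic dienone
Product: 20 triisopropylsilyl enol ether C7=C8(OTIPS) with C6(CH3)2, via lithium enolate 19 (not isolated)
Conditions: CuI, MeLi (Me2CuLi, 3 equiv), Et2O, −40 → 0 °C; then TIPSOTf (4 equiv), Et3N, −78 → 0 °C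
Reagents that add atoms: lithium dimethylcuprate, [Li+].C[Cu-]C; triisopropylsilyl trifluoromethanesulfonate, CC(C)[Si](C(C)C)(C(C)C)OS(=O)(=O)C(F)(F)F
Why: Cuprate conjugate addition to the β-methyl enone makes C6 the gem-dimethyl quaternary carbon (no stereocentre arises), and O-silylation of the regiodefined enolate fixes C7 as the site of oxygenation.

**Step 13**
Reactants: 20 triisopropylsilyl enol ether
Product: 22 C8 ketone with C7–OTIPS on the C4 face and C9–OTBS on the C11 face, via silyloxy epoxide 21 (not isolated)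
Conditions: dimethyldioxirane (1.1 equiv, acetone), CH2Cl2, −78 °C; then PPTS (cat.), 0 °C
Reagents that add atoms: dimethyldioxirane, CC1(C)OO1
Why: Rubottom oxidation, in which the electron-rich silyl enol ether is epoxidised far faster than the C2=C3 alkene and from the face anti to the neighbouring C9 silyloxy group; the epoxide opens with 1,4-silyl shift to the α-silyloxy ketone, setting C7.

**Step 14**
Reactants: 22 C8 ketone with C7–OTIPS and C9–OTBS
Product: 23 C1 enone (C1(=O)–C2=C3) of 22
Conditions: CrO3 (15 equiv), 3,5-dimethylpyrazole (15 equiv), CH2Cl2, −20 °C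
Reagents that add atoms: chromium trioxide, O=[Cr](=O)=O
Why: Allylic oxidation of the ring CH2 next to the trisubstituted alkene (the α-pinene to verbenone change); the bridgehead allylic C4–H gives no conjugated radical and the allylic methyl is less reactive than the ring methylene.

**Step 15**
Reactants: 23 C1 enone with C7–OTIPS and C9–OTBS
Product: 24 C9 alcohol (C7–OTIPS kept)
Conditions: HF·pyridine, pyridine, THF, 0 → 20 °C
Reagents that add atoms: none
Why: Size-selective desilylation, the tert-butyldimethylsilyl ether being cleaved much faster than the triisopropylsilyl ether in an otherwise similar environment.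

**Step 16**
Reactants: 24 C9 alcohol; 25 (R)-2-methylbutanoic acid
Product: 26 C9 (R)-2-methylbutanoate (C7–OTIPS, C8 ketone, C1 enone)
Conditions: 25 (1.5 equiv), 2-methyl-6-nitrobenzoic anhydride (1.6 equiv), DMAP (0.3 equiv), Et3N (3 equiv), CH2Cl2, 20 → 40 °C
Reagents that add atoms: none
Why: Shiina esterification through the mixed anhydride acylates the only free, hindered hydroxyl under mild conditions that should leave the α-stereocentre of the acid intact.

**Step 17**
Reactants: 26 C9 (R)-2-methylbutanoate with C7–OTIPS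
Product: 27 C7 alcohol (α-hydroxy ketone at C7/C8)
Conditions: 48% aq. HF, MeCN, 0 → 20 °C
Reagents that add atoms: none
Why: Acidic fluoride desilylation frees the C7 hydroxyl without base, so the α-acyloxy ketone and the centres flanking C8 are not put at risk.

**Step 18**
Reactants: 27 C7 alcohol
Product: 28 7,8-diol (C7–OH on the C4 face, C8–OH on the C11 face, cis to the C9 ester)
Conditions: Me4NBH(OAc)3 (5 equiv), AcOH/MeCN (1:1), −30 °C
Reagents that add atoms: none
Why: Hydroxyl-directed reduction, in which the borohydride bound to the C7 oxygen delivers hydride to the same face of the C8 ketone and gives the trans-7,8-diol; the C1 enone has no neighbouring hydroxyl and is not reduced.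

**Step 19**
Reactants: 28 7,8-diol; 29 angelic acid ((Z)-2-methylbut-2-enoic acid)
Product: 30 target (CNP0202800.1)
Conditions: 29 (3 equiv), 2,4,6-trichlorobenzoyl chloride (3 equiv), Et3N (3.5 equiv), toluene, 20 °C, 2 h; then 28, toluene, 75 °C
Reagents that add atoms: none
Why: Yamaguchi-type acylation with the preformed mixed anhydride, run without DMAP so that the (Z)-acyl group does not isomerise, should favour the C8 hydroxyl, flanked by two methine carbons, over the neopentyl C7 hydroxyl next to quaternary C6.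

**Compound list**

1 | methyl (2E)-3,7-dimethylocta-2,6-dienoate (methyl geranate) | COC(=O)/C=C(\C)CCC=C(C)C | starting material
2 | methyl (2E,6E)-8-hydroxy-3,7-dimethylocta-2,6-dienoate | COC(=O)/C=C(\C)CC/C=C(\C)CO | intermediate (not isolated)
3 | methyl (2E,6E)-3,7-dimethyl-8-oxoocta-2,6-dienoate | COC(=O)/C=C(\C)CC/C=C(\C)C=O | intermediate
4 | ethynyltrimethylsilane | C#C[Si](C)(C)C | starting material
5 | methyl (2E,6E,8S)-8-hydroxy-3,7-dimethyl-10-(trimethylsilyl)deca-2,6-dien-9-ynoate | COC(=O)/C=C(\C)CC/C=C(\C)[C@H](O)C#C[Si](C)(C)C | intermediate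
6 | methyl (2E,6E,8S)-8-(tert-butyldimethylsilyloxy)-3,7-dimethyl-10-(trimethylsilyl)deca-2,6-dien-9-ynoate | COC(=O)/C=C(\C)CC/C=C(\C)[C@H](O[Si](C)(C)C(C)(C)C)C#C[Si](C)(C)C | intermediate
7 | (2E,6E,8R)-8-(tert-butyldimethylsilyloxy)-3,7-dimethyldeca-2,6-dien-9-ynoic acid | OC(=O)/C=C(\C)CC/C=C(\C)[C@H](O[Si](C)(C)C(C)(C)C)C#C | intermediate
8 | (2E,6E,8R)-8-(tert-butyldimethylsilyloxy)-3,7-dimethyldeca-2,6-dien-9-ynoyl chloride (key-step precursor) | ClC(=O)/C=C(\C)CC/C=C(\C)[C@H](O[Si](C)(C)C(C)(C)C)C#C | intermediate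
9 | (6E,8R)-8-(tert-butyldimethylsilyloxy)-7-methyl-3-methylidenedeca-1,6-dien-9-yn-1-one (vinylketene) | O=C=CC(=C)CC/C=C(\C)[C@H](O[Si](C)(C)C(C)(C)C)C#C | intermediate (not isolated)
10 | 7-methyl-2-methylidene-7-[(1R)-1-(tert-butyldimethylsilyloxy)prop-2-yn-1-yl]bicyclo[3.1.1]heptan-6-one (key-step product; 7-methyl syn to the three-carbon bridge) | O=C1[C@H]2CCC(=C)[C@@H]1[C@@]2(C)[C@H](O[Si](C)(C)C(C)(C)C)C#C | intermediate
11 | allylic sulfinic acid: C2=C3 alkene, CH2–S(O)OH on C3 | O=C1[C@H]2CC=C(CS(=O)O)[C@@H]1[C@@]2(C)[C@H](O[Si](C)(C)C(C)(C)C)C#C | intermediate (not isolated)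
12 | rearranged sulfinic acid: S(O)OH on C2 (either epimer), C3=CH2 | O=C1[C@H]2CC(S(=O)O)C(=C)[C@@H]1[C@@]2(C)[C@H](O[Si](C)(C)C(C)(C)C)C#C | intermediate (not isolated)
13 | 2,7-dimethyl-7-[(1R)-1-(tert-butyldimethylsilyloxy)prop-2-yn-1-yl]bicyclo[3.1.1]hept-2-en-6-one | O=C1[C@H]2CC=C(C)[C@@H]1[C@@]2(C)[C@H](O[Si](C)(C)C(C)(C)C)C#C | intermediate
14 | 6-(1-methoxyethylidene) enol ether of 13 (E/Z mixture at C5=C6) | COC(C)=C1[C@H]2CC=C(C)[C@@H]1[C@@]2(C)[C@H](O[Si](C)(C)C(C)(C)C)C#C | intermediate
15 | lithium acetylide of 14 | COC(C)=C1[C@H]2CC=C(C)[C@@H]1[C@@]2(C)[C@H](O[Si](C)(C)C(C)(C)C)C#[C-].[Li+] | intermediate (not isolated)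
16 | diethyl alkynylphosphonate of 14 | COC(C)=C1[C@H]2CC=C(C)[C@@H]1[C@@]2(C)[C@H](O[Si](C)(C)C(C)(C)C)C#CP(=O)(OCC)OCC | intermediate
17 | C5-acetyl, C8-keto, C7-(diethoxyphosphoryl)methyl compound (acetyl on the face of the C9 chain) | CC(=O)[C@@H]1[C@H]2CC=C(C)[C@@H]1[C@@]2(C)[C@H](O[Si](C)(C)C(C)(C)C)C(=O)CP(=O)(OCC)OCC | intermediate
18 | tricyclic dienone: C6(CH3)=C7–C8(=O), C9–OTBS (C11 face), C2=C3 | O=C1C=C(C)[C@@H]2[C@H]3CC=C(C)[C@@H]2[C@@]3(C)[C@@H]1O[Si](C)(C)C(C)(C)C | intermediate
19 | lithium enolate (C7=C8–OLi) with C6(CH3)2 | [Li+].[O-]C1=CC(C)(C)[C@@H]2[C@H]3CC=C(C)[C@@H]2[C@@]3(C)[C@@H]1O[Si](C)(C)C(C)(C)C | intermediate (not isolated)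
20 | triisopropylsilyl enol ether (C7=C8–OTIPS) | CC(C)[Si](C(C)C)(C(C)C)OC1=CC(C)(C)[C@@H]2[C@H]3CC=C(C)[C@@H]2[C@@]3(C)[C@@H]1O[Si](C)(C)C(C)(C)C | intermediate
21 | C7–C8 silyloxy epoxide (oxygen on the C4 face) | CC(C)[Si](C(C)C)(C(C)C)O[C@]12O[C@H]1C(C)(C)[C@@H]3[C@H]4CC=C(C)[C@@H]3[C@@]4(C)[C@@H]2O[Si](C)(C)C(C)(C)C | intermediate (not isolated)
22 | C8 ketone, C7–OTIPS (C4 face), C9–OTBS (C11 face) | O=C1[C@@H](O[Si](C(C)C)(C(C)C)C(C)C)C(C)(C)[C@@H]2[C@H]3CC=C(C)[C@@H]2[C@@]3(C)[C@@H]1O[Si](C)(C)C(C)(C)C | intermediate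
23 | C1 enone of 22 | O=C1[C@@H](O[Si](C(C)C)(C(C)C)C(C)C)C(C)(C)[C@@H]2[C@H]3C(=O)C=C(C)[C@@H]2[C@@]3(C)[C@@H]1O[Si](C)(C)C(C)(C)C | intermediate
24 | C9 alcohol (C7–OTIPS, C8 ketone, C1 enone) | O=C1[C@@H](O[Si](C(C)C)(C(C)C)C(C)C)C(C)(C)[C@@H]2[C@H]3C(=O)C=C(C)[C@@H]2[C@@]3(C)[C@@H]1O | intermediate
25 | (R)-2-methylbutanoic acid | CC[C@@H](C)C(=O)O | starting material
26 | C9 (R)-2-methylbutanoate (C7–OTIPS, C8 ketone) | O=C1[C@@H](O[Si](C(C)C)(C(C)C)C(C)C)C(C)(C)[C@@H]2[C@H]3C(=O)C=C(C)[C@@H]2[C@@]3(C)[C@@H]1OC(=O)[C@H](C)CC | intermediate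
27 | C7 alcohol (C8 ketone, C9 ester) | O=C1[C@@H](O)C(C)(C)[C@@H]2[C@H]3C(=O)C=C(C)[C@@H]2[C@@]3(C)[C@@H]1OC(=O)[C@H](C)CC | intermediate
28 | trans-7,8-diol with C9 (R)-2-methylbutanoate | O[C@@H]1[C@@H](O)C(C)(C)[C@@H]2[C@H]3C(=O)C=C(C)[C@@H]2[C@@]3(C)[C@@H]1OC(=O)[C@H](C)CC | intermediate
29 | angelic acid ((Z)-2-methylbut-2-enoic acid) | C/C=C(/C)C(=O)O | starting material
30 | CNP0202800.1: C7–OH, C8 O-angeloyl, C9 O-[(R)-2-methylbutanoyl], C1 enone | C/C=C(/C)C(=O)O[C@@H]1[C@@H](O)C(C)(C)[C@@H]2[C@H]3C(=O)C=C(C)[C@@H]2[C@@]3(C)[C@@H]1OC(=O)[C@H](C)CC | target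

**Totals.** Total step count: 19. Longest linear sequence: 19 steps (1 to 30); compounds 4, 25 and 29 enter as single building blocks.

**Steps most likely to fail**

Step 6 (key step). What may go wrong: proton loss from C2 instead of the C3 methyl gives a linear vinylketene that cannot reach the alkene, and at reflux this ketene and the slowly formed productive one are drained into dimers and oligomers; the high temperature also erodes the facial preference set by C9. Fallback: ketene 9 is generated by 1,2-elimination from a deconjugated acid chloride. Setting out from ester 6, kinetic γ-deprotonation at the syn methyl group (LiN(iPr)2, HMPA, THF, −78 °C) and α-protonation with AcOH give the 3-methylidene ester, methyl (6E,8S)-8-(tert-butyldimethylsilyloxy)-7-methyl-3-methylidene-10-(trimethylsilyl)dec-6-en-9-ynoate F1. LiOH in THF/MeOH/H2O gives the acid, (6E,8R)-8-(tert-butyldimethylsilyloxy)-7-methyl-3-methylidenedec-6-en-9-ynoic acid F2 (any reconjugated acid is 7). The α-chloroenamine of step 5 gives the acid chloride, (6E,8R)-8-(tert-butyldimethylsilyloxy)-7-methyl-3-methylidenedec-6-en-9-ynoyl chloride F3. Its doubly activated C4 protons are removed by Et3N already at 20–60 °C, so only ketene 9 can form; it cyclises and the route is rejoined at 10.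

Step 11. What may go wrong: the phosphonate anion adds sluggishly to the hindered methyl ketone, so that epimerisation at C9 or intermolecular condensation overtakes closure of the bridged ring. Fallback: a reductive aldol (Reformatsky-type) closure. Setting out from 14, the acetylide 15 is quenched with CBr4 at −78 °C to give the bromoalkyne of 14 F4. The gold-catalysed hydration and hydrolysis of step 10 then give the C5-acetyl bromomethyl ketone F5. SmI2 (2.2 equiv, THF, −78 °C) forms the samarium enolate at C7, which adds to the C6 ketone within a chelate to give the tricyclic β-hydroxy ketone F6. Dehydration (MsCl, Et3N, then DBU) returns the route at enone 18.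

Step 19. What may go wrong: the activated (Z)-2-methylbut-2-enoyl donor reacts slowly at the crowded C8 hydroxyl, which leaves time for Z-to-E isomerisation of the acyl group, migration of the C9 acyl group to the cis C8 hydroxyl and acylation at C7. Fallback: the angelate is built on the molecule. Setting out from 28, 2-[bis(2,2,2-trifluoroethoxy)phosphoryl]propanoic acid (EDC, DMAP cat., CH2Cl2, 0 °C), a saturated donor that cannot isomerise, acylates the C8 hydroxyl to give the C8 phosphonopropanoate of 28 F7. Still–Gennari olefination (KN(SiMe3)2 1 equiv, 18-crown-6, THF, −78 °C, then CH3CHO) forms the (Z)-2-methylbut-2-enoate and arrives at target 30.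

**Further compounds**

F1 | step 6 | methyl (6E,8S)-8-(tert-butyldimethylsilyloxy)-7-methyl-3-methylidene-10-(trimethylsilyl)dec-6-en-9-ynoate | COC(=O)CC(=C)CC/C=C(\C)[C@H](O[Si](C)(C)C(C)(C)C)C#C[Si](C)(C)C
F2 | step 6 | (6E,8R)-8-(tert-butyldimethylsilyloxy)-7-methyl-3-methylidenedec-6-en-9-ynoic acid | OC(=O)CC(=C)CC/C=C(\C)[C@H](O[Si](C)(C)C(C)(C)C)C#C
F3 | step 6 | (6E,8R)-8-(tert-butyldimethylsilyloxy)-7-methyl-3-methylidenedec-6-en-9-ynoyl chloride | ClC(=O)CC(=C)CC/C=C(\C)[C@H](O[Si](C)(C)C(C)(C)C)C#C
F4 | step 11 | bromoalkyne of 14 | COC(C)=C1[C@H]2CC=C(C)[C@@H]1[C@@]2(C)[C@H](O[Si](C)(C)C(C)(C)C)C#CBr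
F5 | step 11 | C5-acetyl bromomethyl ketone (C8 ketone, C7 CH2Br) | CC(=O)[C@@H]1[C@H]2CC=C(C)[C@@H]1[C@@]2(C)[C@H](O[Si](C)(C)C(C)(C)C)C(=O)CBr
F6 | step 11 | tricyclic β-hydroxy ketone (C6 carbinol, either epimer; C8 ketone) | O=C1CC(C)(O)[C@@H]2[C@H]3CC=C(C)[C@@H]2[C@@]3(C)[C@@H]1O[Si](C)(C)C(C)(C)C
F7 | step 19 | C8 2-[bis(2,2,2-trifluoroethoxy)phosphoryl]propanoate of 28 (epimers at the phosphonate carbon) | CC(C(=O)O[C@@H]1[C@@H](O)C(C)(C)[C@@H]2[C@H]3C(=O)C=C(C)[C@@H]2[C@@]3(C)[C@@H]1OC(=O)[C@H](C)CC)P(=O)(OCC(F)(F)F)OCC(F)(F)F
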